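**Plan**

- Retrosynthesis: the C8–C12 bond of the cyclopentenone is cut first. The 2-bromo-4-hydroxycyclopent-2-enone ring (C9 ketone, C10(Br)=C11 enone, tertiary carbinol C12 next to the enolisable C8) is the retron of a Piancatelli rearrangement of a 3-bromo-5-alkyl-2-furylcarbinol. Furan C2–C5 become C9–C12, the furan oxygen becomes the C9 carbonyl oxygen, and the carbinol carbon is C8.
- Further cuts: C8–C9 (furylmagnesium + C1–C8 aldehyde), C12–C13 (lithiated 2,3-dibromofuran + (2Z,5Z)-octadienyl bromide), C2=C3 (cross-metathesis) and C4–C5 (allylation).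
- Forward: the ω-chain bromide is made from two alkynes and attached to the furan; the C1–C8 aldehyde is built from L-threitol acetonide; the two halves are joined; the only ring of the skeleton is closed last on the complete chain; one-pot deprotection follows.
- Stereochemistry: C6/C7 come from L-tartaric acid (threitol acetonide), C5 from a matched Brown allylation, the Z-alkenes from Lindlar reduction. C12 is set by torquoselective conrotation relayed from C7 through a zinc chelate to the dioxolane oxygen; C8 is set by equilibration α to the ketone.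
- Helpers: the trans-dioxolane on C6/C7 is a temporary ring that carries the stereocontrol and keeps O5 from trapping the cation; the second furan bromine is the metalation handle. Both are gone at the end.

Key step: step 13

Remark: prostanoid numbering of the target (C1 = ester carbon, C8 and C12 = ring sp3 carbons, C20 = methyl) is used for all intermediates. 2,3-Dibromofuran, (−)-Ipc2B(allyl) solution and i-PrMgCl·LiCl are taken as commercial.

**Step 1**
Reactants: 1 1-bromopent-2-yne; 2 prop-2-yn-1-ol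
Product: 3 octa-2,5-diyn-1-ol
Conditions: CuI, NaI, K2CO3, DMF, rt
Reagents that add atoms: none
Why: Copper(I)-mediated coupling of a terminal alkyne with a propargylic bromide (skipped-diyne synthesis); the copper acetylide substitutes the primary bromide without allene formation.

**Step 2**
Reactants: 3 octa-2,5-diyn-1-ol
Product: 4 (2Z,5Z)-octa-2,5-dien-1-ol
Conditions: H2 (1 atm), Lindlar catalyst, quinoline, EtOAc, rt
Reagents that add atoms: none
Why: Lindlar semihydrogenation; syn delivery of H2 to each alkyne should set both Z double bonds.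

**Step 3**
Reactants: 4 (2Z,5Z)-octa-2,5-dien-1-ol
Product: 5 (2Z,5Z)-1-bromoocta-2,5-diene
Conditions: CBr4, PPh3, CH2Cl2, 0 °C
Reagents that add atoms: carbon tetrabromide, BrC(Br)(Br)Br
Why: Appel bromination of a primary allylic alcohol under neutral conditions, without allylic transposition or Z/E isomerisation.

**Step 4**
Reactants: 6 2,3-dibromofuran; 5 (2Z,5Z)-1-bromoocta-2,5-diene
Product: 8 2,3-dibromo-5-[(2Z,5Z)-octa-2,5-dien-1-yl]furan, via 4,5-dibromo-2-furyllithium 7 (not isolated)
Conditions: LDA, THF, −78 °C; then 5, −78 → 0 °C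
Reagents that add atoms: none
Why: LDA removes the only α-proton of the furan (C5; deprotonation–alkylation of 2,3-dibromofuran is precedented) and the furyllithium is alkylated by SN2 at the primary allylic bromide.

**Step 5**
Reactants: 9 (4S,5S)-2,2-dimethyl-1,3-dioxolane-4,5-dimethanol (2,3-O-isopropylidene-L-threitol)
Product: 10 {(4S,5S)-5-[(benzyloxy)methyl]-2,2-dimethyl-1,3-dioxolan-4-yl}methanol
Conditions: NaH (1.0 equiv), BnBr, Bu4NI (cat.), THF, 0 °C → rt
Reagents that add atoms: benzyl bromide, BrCc1ccccc1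
Why: Williamson monobenzylation of a C2-symmetric diol; both hydroxyls are equivalent, so one monoether results.

**Step 6**
Reactants: 10 {(4S,5S)-5-[(benzyloxy)methyl]-2,2-dimethyl-1,3-dioxolan-4-yl}methanol
Product: 11 (4R,5S)-5-[(benzyloxy)methyl]-2,2-dimethyl-1,3-dioxolane-4-carbaldehyde (4-O-benzyl-2,3-O-isopropylidene-L-threose)
Conditions: TEMPO (cat.), PhI(OAc)2, CH2Cl2, rt
Reagents that add atoms: none
Why: TEMPO/PhI(OAc)2 oxidation of a primary alcohol stops at the aldehyde and should not epimerise the α-alkoxy centre.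

**Step 7**
Reactants: 11 (4R,5S)-5-[(benzyloxy)methyl]-2,2-dimethyl-1,3-dioxolane-4-carbaldehyde
Product: 12 (1S)-1-{(4S,5S)-5-[(benzyloxy)methyl]-2,2-dimethyl-1,3-dioxolan-4-yl}but-3-en-1-ol (5S, anti to O6)
Conditions: (−)-Ipc2B(allyl) (from (+)-α-pinene), Et2O, −78 °C; then NaOH, H2O2
Reagents that add atoms: (−)-B-allyldiisopinocampheylborane, C=CCB([C@@H]1C[C@@H]2C[C@H]([C@H]1C)C2(C)C)[C@@H]1C[C@@H]2C[C@H]([C@H]1C)C2(C)C
Why: Brown allylboration through a chair Zimmerman–Traxler transition state; this reagent attacks the Si face, which is also the Felkin–Anh face of the (R)-α-alkoxy aldehyde (matched pair), so C5 should be set S, anti to the C6 oxygen.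

**Step 8**
Reactants: 12 (1S)-1-{(4S,5S)-5-[(benzyloxy)methyl]-2,2-dimethyl-1,3-dioxolan-4-yl}but-3-en-1-ol
Product: 13 tert-butyl{[(1S)-1-{(4R,5S)-5-[(benzyloxy)methyl]-2,2-dimethyl-1,3-dioxolan-4-yl}but-3-en-1-yl]oxy}dimethylsilane
Conditions: TBSOTf, 2,6-lutidine, CH2Cl2, −78 → 0 °C
Reagents that add atoms: tert-butyldimethylsilyl triflate, CC(C)(C)[Si](C)(C)OS(=O)(=O)C(F)(F)F
Why: Silylation of a hindered secondary alcohol with a silyl triflate; the TBS ether later keeps O5 from acting as a nucleophile.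

**Step 9**
Reactants: 13 tert-butyl{[(1S)-1-{(4R,5S)-5-[(benzyloxy)methyl]-2,2-dimethyl-1,3-dioxolan-4-yl}but-3-en-1-yl]oxy}dimethylsilane
Product: 14 methyl (2E,5S)-5-[(tert-butyldimethylsilyl)oxy]-5-{(4R,5S)-5-[(benzyloxy)methyl]-2,2-dimethyl-1,3-dioxolan-4-yl}pent-2-enoate
Conditions: methyl acrylate (4 equiv), Hoveyda–Grubbs II (3 mol %), CH2Cl2, 40 °C
Reagents that add atoms: methyl acrylate, C=CC(=O)OC
Why: Olefin cross-metathesis of a terminal alkene with an acrylate is selective for the E cross-product and adds C1–C2 with the ester.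

**Step 10**
Reactants: 14 methyl (2E,5S)-5-[(tert-butyldimethylsilyl)oxy]-5-{(4R,5S)-5-[(benzyloxy)methyl]-2,2-dimethyl-1,3-dioxolan-4-yl}pent-2-enoate
Product: 15 methyl (5S)-5-[(tert-butyldimethylsilyl)oxy]-5-[(4R,5S)-5-(hydroxymethyl)-2,2-dimethyl-1,3-dioxolan-4-yl]pentanoate
Conditions: H2 (1 atm), Pd(OH)2/C, EtOAc–EtOH, rt
Reagents that add atoms: none
Why: Heterogeneous hydrogenation saturates the enoate and hydrogenolyses the benzyl ether in one operation, before any Z-alkene or C–Br bond is present.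

**Step 11**
Reactants: 15 methyl (5S)-5-[(tert-butyldimethylsilyl)oxy]-5-[(4R,5S)-5-(hydroxymethyl)-2,2-dimethyl-1,3-dioxolan-4-yl]pentanoate
Product: 16 methyl (5S)-5-[(tert-butyldimethylsilyl)oxy]-5-[(4R,5R)-5-formyl-2,2-dimethyl-1,3-dioxolan-4-yl]pentanoate
Conditions: TEMPO (cat.), PhI(OAc)2, CH2Cl2, rt; used directly
Reagents that add atoms: none
Why: The same mild primary-alcohol oxidation as in step 6 gives the C8 aldehyde without touching the C7 centre.

**Step 12**
Reactants: 8 2,3-dibromo-5-[(2Z,5Z)-octa-2,5-dien-1-yl]furan; 16 methyl (5S)-5-[(tert-butyldimethylsilyl)oxy]-5-[(4R,5R)-5-formyl-2,2-dimethyl-1,3-dioxolan-4-yl]pentanoate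
Product: 18 methyl (5S)-5-[(tert-butyldimethylsilyl)oxy]-5-{(4R,5S)-5-[(RS)-{3-bromo-5-[(2Z,5Z)-octa-2,5-dien-1-yl]furan-2-yl}(hydroxy)methyl]-2,2-dimethyl-1,3-dioxolan-4-yl}pentanoate, via 3-bromo-5-octadienyl-2-furylmagnesium chloride 17 (not isolated)
Conditions: i-PrMgCl·LiCl, THF, −30 °C; then 16, −78 → −20 °C; aqueous work-up
Reagents that add atoms: none
Why: Bromine–magnesium exchange (turbo-Grignard) takes the α-bromine at C2 and leaves the β-bromine, and the furyl Grignard adds to the aldehyde much faster than to the methyl ester; C8 is formed as a mixture, which does not matter because it is planarised in step 13.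

**Step 13**
Reactants: 18 methyl (5S)-5-[(tert-butyldimethylsilyl)oxy]-5-{(4R,5S)-5-[(RS)-{3-bromo-5-[(2Z,5Z)-octa-2,5-dien-1-yl]furan-2-yl}(hydroxy)methyl]-2,2-dimethyl-1,3-dioxolan-4-yl}pentanoate
Product: 20 methyl (5S)-5-[(tert-butyldimethylsilyl)oxy]-5-{(4R,5S)-5-[(1R,5S)-3-bromo-5-hydroxy-5-[(2Z,5Z)-octa-2,5-dien-1-yl]-2-oxocyclopent-3-en-1-yl]-2,2-dimethyl-1,3-dioxolan-4-yl}pentanoate, via kinetic C8 epimer 19 (not isolated)
Conditions: ZnCl2 (2 equiv), acetone–H2O (5:1), pH ≈ 6, 60 °C, 24–48 h
Reagents that add atoms: water, O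
Why: Zn(II)-assisted loss of the C8 hydroxyl gives the furfuryl (2-alkylidenefuranium) cation with C7 syn to the ring oxygen (A(1,3) strain against the C10 bromine), water adds to the alkyl-bearing furan carbon (C12), the hemiketal opens to the 1,4-dioxygenated pentadienyl cation C8=C9(O–Zn)–C10(Br)=C11–C12(+)(OH)R and proton loss after ring closure gives the enone; this is a Piancatelli rearrangement, the closest precedent being 5-alkyl-2-furylcarbinols giving 4-alkyl-4-hydroxycyclopent-2-enones. The five-membered ring is closed by a thermal conrotatory 4π electrocyclisation that forms the C8–C12 bond (Nazarov-type, formally 5-endo). C12 is set by torquoselectivity: its hydroxyl rotates outward (donor preference, the usual trans outcome) and the sense of conrotation is fixed by the six-membered zinc chelate (or hydrogen bond) between the C9 oxygen and the dioxolane oxygen on C7, in which C6 covers one face of C8, so that the C8–C12 bond forms anti to C6 (Fráter–Seebach-type) and C12 should come out S. C8 is formed first trans to the 12-OH (19) and, being the only enolisable position, should equilibrate under the reaction conditions to the more stable isomer 20 with the two carbon chains trans (8R). The step needs water attack at C12 (attack at C8 only regenerates 18), no trapping of the cation by O5 (silylated, and the trans-dioxolane forbids the trans-fused tetrahydrofuran) and retention of the C–Br bond, which the C10 position secures by ending as the α-bromine of the enone.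

**Step 14**
Reactants: 20 methyl (5S)-5-[(tert-butyldimethylsilyl)oxy]-5-{(4R,5S)-5-[(1R,5S)-3-bromo-5-hydroxy-5-[(2Z,5Z)-octa-2,5-dien-1-yl]-2-oxocyclopent-3-en-1-yl]-2,2-dimethyl-1,3-dioxolan-4-yl}pentanoate
Product: 21 methyl (5S,6S,7S)-7-[(1R,5S)-3-bromo-5-hydroxy-5-[(2Z,5Z)-octa-2,5-dien-1-yl]-2-oxocyclopent-3-en-1-yl]-5,6,7-trihydroxyheptanoate (CNP0143456.1)
Conditions: HCl (ca. 0.1 M) in MeOH, 0 °C → rt; NaHCO3 before concentration
Reagents that add atoms: none
Why: Acid-catalysed methanolysis cleaves the TBS ether and transketalises the acetonide in one pot, methanol as solvent keeps the 5-hydroxy ester from lactonising, and no stereocentre is touched.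

**Compound list**

1 | 1-bromopent-2-yne | CCC#CCBr | starting material
2 | prop-2-yn-1-ol | C#CCO | starting material
3 | octa-2,5-diyn-1-ol | CCC#CCC#CCO | intermediate
4 | (2Z,5Z)-octa-2,5-dien-1-ol | CC/C=C\C/C=C\CO | intermediate
5 | (2Z,5Z)-1-bromoocta-2,5-diene | CC/C=C\C/C=C\CBr | intermediate
6 | 2,3-dibromofuran | Brc1ccoc1Br | starting material
7 | 4,5-dibromo-2-furyllithium | [Li]c1cc(Br)c(Br)o1 | intermediate
8 | 2,3-dibromo-5-[(2Z,5Z)-octa-2,5-dien-1-yl]furan | CC/C=C\C/C=C\Cc1cc(Br)c(Br)o1 | intermediate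
9 | (4S,5S)-2,2-dimethyl-1,3-dioxolane-4,5-dimethanol | OC[C@@H]1OC(C)(C)O[C@H]1CO | starting material
10 | {(4S,5S)-5-[(benzyloxy)methyl]-2,2-dimethyl-1,3-dioxolan-4-yl}methanol | OC[C@@H]1OC(C)(C)O[C@H]1COCc1ccccc1 | intermediate
11 | (4R,5S)-5-[(benzyloxy)methyl]-2,2-dimethyl-1,3-dioxolane-4-carbaldehyde | O=C[C@@H]1OC(C)(C)O[C@H]1COCc1ccccc1 | intermediate
12 | (1S)-1-{(4S,5S)-5-[(benzyloxy)methyl]-2,2-dimethyl-1,3-dioxolan-4-yl}but-3-en-1-ol | C=CC[C@H](O)[C@@H]1OC(C)(C)O[C@H]1COCc1ccccc1 | intermediate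
13 | TBS ether of 12 | C=CC[C@H](O[Si](C)(C)C(C)(C)C)[C@@H]1OC(C)(C)O[C@H]1COCc1ccccc1 | intermediate
14 | methyl (2E,5S)-5-(TBS-oxy)-5-{(4R,5S)-5-[(benzyloxy)methyl]-2,2-dimethyl-1,3-dioxolan-4-yl}pent-2-enoate | COC(=O)/C=C/C[C@H](O[Si](C)(C)C(C)(C)C)[C@@H]1OC(C)(C)O[C@H]1COCc1ccccc1 | intermediate
15 | methyl (5S)-5-(TBS-oxy)-5-[(4R,5S)-5-(hydroxymethyl)-2,2-dimethyl-1,3-dioxolan-4-yl]pentanoate | COC(=O)CCC[C@H](O[Si](C)(C)C(C)(C)C)[C@@H]1OC(C)(C)O[C@H]1CO | intermediate
16 | methyl (5S)-5-(TBS-oxy)-5-[(4R,5R)-5-formyl-2,2-dimethyl-1,3-dioxolan-4-yl]pentanoate | COC(=O)CCC[C@H](O[Si](C)(C)C(C)(C)C)[C@@H]1OC(C)(C)O[C@H]1C=O | intermediate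
17 | 3-bromo-5-[(2Z,5Z)-octa-2,5-dien-1-yl]-2-furylmagnesium chloride | CC/C=C\C/C=C\Cc1cc(Br)c([Mg]Cl)o1 | intermediate
18 | furylcarbinol (C8 epimer mixture; 5-O-TBS, 6,7-O-isopropylidene) | CC/C=C\C/C=C\Cc1cc(Br)c(o1)C(O)[C@@H]1OC(C)(C)O[C@H]1[C@@H](O[Si](C)(C)C(C)(C)C)CCCC(=O)OC | intermediate
19 | (8S,12S) cyclopentenone, the C8 epimer of 20 | CC/C=C\C/C=C\C[C@@]1(O)C=C(Br)C(=O)[C@H]1[C@@H]2OC(C)(C)O[C@H]2[C@@H](O[Si](C)(C)C(C)(C)C)CCCC(=O)OC | intermediate
20 | (8R,12S) cyclopentenone (5-O-TBS, 6,7-O-isopropylidene target) | CC/C=C\C/C=C\C[C@@]1(O)C=C(Br)C(=O)[C@@H]1[C@@H]2OC(C)(C)O[C@H]2[C@@H](O[Si](C)(C)C(C)(C)C)CCCC(=O)OC | intermediate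
21 | methyl (5S,6S,7S)-7-[(1R,5S)-3-bromo-5-hydroxy-5-[(2Z,5Z)-octa-2,5-dien-1-yl]-2-oxocyclopent-3-en-1-yl]-5,6,7-trihydroxyheptanoate | CC/C=C\C/C=C\C[C@@]1(O)C=C(Br)C(=O)[C@@H]1[C@H](O)[C@@H](O)[C@@H](O)CCCC(=O)OC | target

**Step count**

Total: 14 steps. Longest linear sequence: 10 steps (9 → 21, steps 5–14); the furan branch is 4 steps (steps 1–4) before the union.

**Steps most likely to fail**

1. Step 13. Ionisation of the α-oxygenated, bromine-deactivated furfuryl carbinol may be slower than loss of the acetal or silyl group. The conrotation may be too little face-selective if the non-chelated rotamer competes, and O7 may undergo β-elimination from the enol during the C8 equilibration.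

2. Step 4. Halogen migration in the lithiated dibromofuran may outrun the slow alkylation, and the doubly activated CH2 of the product may quench the furyllithium by proton transfer. Fallback, setting out from 5 and coming back at 18 (it replaces steps 4 and 12): 2-furyllithium (furan, n-BuLi, THF), which carries no halogen and can be used in excess, is alkylated with 5 to give 2-[(2Z,5Z)-octa-2,5-dien-1-yl]furan F1. NBS (DMF, −20 °C) brominates the free α-position to give 2-bromo-5-[(2Z,5Z)-octa-2,5-dien-1-yl]furan F2. LDA (THF, −78 °C) then induces the known base-mediated halogen migration of 2-bromo-5-alkylfurans to 3-bromo-5-[(2Z,5Z)-octa-2,5-dien-1-yl]-2-furyllithium F3 (not isolated), which is added to aldehyde 16 to give 18.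

3. Step 14. Prolonged protic acid may dehydrate the aldol-type 7-hydroxy ketone or lactonise the ester onto O5 while the hindered silyl ether and the trans-dioxolane are still being cleaved. Fallback, setting out from 20 and coming back at 21: the two groups are removed by orthogonal, aprotic means. HF·pyridine (pyridine-buffered, THF, 0 °C) first gives the 5-hydroxy 6,7-acetonide F4; the acetonide of F4 is then cleaved by Me2BBr (CH2Cl2, −78 °C, NaHCO3 quench) to give 21.

**Further compounds**

F1 | step 4 | 2-[(2Z,5Z)-octa-2,5-dien-1-yl]furan | CC/C=C\C/C=C\Cc1ccco1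
F2 | step 4 | 2-bromo-5-[(2Z,5Z)-octa-2,5-dien-1-yl]furan | CC/C=C\C/C=C\Cc1ccc(Br)o1
F3 | step 4 | 3-bromo-5-[(2Z,5Z)-octa-2,5-dien-1-yl]-2-furyllithium | CC/C=C\C/C=C\Cc1cc(Br)c([Li])o1
F4 | step 14 | 6,7-O-isopropylidene derivative of target 21 (free 5-OH) | CC/C=C\C/C=C\C[C@@]1(O)C=C(Br)C(=O)[C@@H]1[C@@H]2OC(C)(C)O[C@H]2[C@@H](O)CCCC(=O)OC
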